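Retrosynthesis: in the γ-lactone (oxolane numbering: O1, C2 chain, C3 CO2H, C4 =CH2, C5 C=O) the exocyclic C4=CH2 is cut first. The ring bond C2–C3 is then traced to a 1,2-shift in a six-membered 4-diazo-oxane-2,5-dione whose ketone carbon is extruded as the C3 carboxyl.
The oxane ring goes back to an (S)-2-furylcarbinol, the furyl–carbonyl bond to an acylation of furan, and the CH3–CO bond of the side chain to methyl addition to ω-pentadecalactone.
Forward: C16 keto acid from the macrolactone, acylfuran, six-membered ring by oxidative furan expansion, saturated keto lactone, diazo ketone, five-membered lactone by ring contraction, α-methylene, then release of the side-chain ketone.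
Stereochemistry: C2 comes from asymmetric transfer hydrogenation of the furyl ketone and passes through the 1,2-shift with retention; C3 is set during the ring contraction by protonation of the acid enol on the face away from the chain (cis).
Enabling feature: the carboxyl-bearing ring carbon C3 is bonded directly to the oxygen- and chain-bearing C2 of the five-membered lactone. This is the pattern left when a ketone carbon is excised from between these two atoms of a six-membered keto lactone and reappears as the carboxyl group.

Key step: step 10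

Remark: the (S,S)-TsDPEN ruthenium catalyst is assumed to show the same sense of induction with the 2-furyl ketone as with aryl alkyl ketones (furyl in the place of aryl), which gives the S carbinol; water, a co-reactant of steps 6, 10 and 13, is carried as compound 10.

Step 1
Reactants: 1 ω-pentadecalactone (oxacyclohexadecan-2-one)
Product: 3 16-hydroxyhexadecan-2-one, via Weinreb amide 2 (not isolated)
Conditions: MeNH(OMe)·HCl, iPrMgCl, THF, −20 °C; then MeMgBr, 0 °C to rt; aq NH4Cl
Reagents that add atoms: methylmagnesium bromide, C[Mg]Br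
Why: The chloromagnesium amide of N,O-dimethylhydroxylamine opens the macrolactone to the Weinreb amide, and the Grignard reagent then adds only once because the N-methoxy chelate holds the tetrahedral adduct until work-up (Weinreb ketone synthesis run in one pot from an ester).

Step 2
Reactants: 3 16-hydroxyhexadecan-2-one
Product: 4 15-oxohexadecanoic acid
Conditions: TEMPO (cat), NaOCl (cat), NaClO2, MeCN/phosphate buffer pH 6.7, 35 °C
Reagents that add atoms: sodium chlorite, [Na+].[O-]Cl=O
Why: Oxoammonium oxidation takes the primary alcohol to the aldehyde and chlorite carries it on to the acid (TEMPO oxidation coupled to a Pinnick-type oxidation), the ketone being inert to both oxidants.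

Step 3
Reactants: 4 15-oxohexadecanoic acid; 5 furan
Product: 7 1-(furan-2-yl)hexadecane-1,15-dione, via mixed anhydride 6 (not isolated)
Conditions: (CF3CO)2O, CH2Cl2, 0 °C; then furan (excess), 0 °C to rt
Reagents that add atoms: none
Why: The acyl trifluoroacetate is electrophilic enough to acylate the π-excessive furan at C2 without a Lewis acid, and the resulting ketone deactivates the ring against a second acylation (Friedel–Crafts acylation).

Step 4
Reactants: 7 1-(furan-2-yl)hexadecane-1,15-dione
Product: 8 1-(furan-2-yl)-14-(2-methyl-1,3-dioxolan-2-yl)tetradecan-1-one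
Conditions: (Me3SiOCH2)2, Me3SiOTf (cat), CH2Cl2, −78 to −20 °C; pyridine quench
Reagents that add atoms: 1,2-bis(trimethylsilyloxy)ethane, C[Si](C)(C)OCCO[Si](C)(C)C
Why: Under silyl triflate catalysis at low temperature the saturated methyl ketone is converted to its dioxolane while the furyl ketone, a vinylogous ester conjugated with the ring oxygen, is left alone (chemoselective Noyori acetalisation).

Step 5
Reactants: 8 1-(furan-2-yl)-14-(2-methyl-1,3-dioxolan-2-yl)tetradecan-1-one
Product: 9 (1S)-1-(furan-2-yl)-14-(2-methyl-1,3-dioxolan-2-yl)tetradecan-1-ol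
Conditions: RuCl[(S,S)-TsDPEN](p-cymene) (1 mol %), HCO2Na, CTAB, H2O/CH2Cl2, rt
Reagents that add atoms: none
Why: In the Noyori–Ikariya asymmetric transfer hydrogenation the ruthenium hydride and the ligand N–H deliver hydride and proton through an outer-sphere six-membered transition state to the Re face of the heteroaryl ketone, which should give the S carbinol, and the near-neutral formate medium spares the dioxolane.

Step 6
Reactants: 9 (1S)-1-(furan-2-yl)-14-(2-methyl-1,3-dioxolan-2-yl)tetradecan-1-ol; 10 water
Product: 11 (2S)-6-hydroxy-2-[13-(2-methyl-1,3-dioxolan-2-yl)tridecyl]-2H-pyran-3(6H)-one (both anomers)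
Conditions: NBS, NaHCO3, THF/H2O (4:1), 0 °C
Reagents that add atoms: none
Why: Electrophilic bromination and hydration of the furan, followed by recyclisation through the carbinol oxygen, expand the ring to the pyranone hemiacetal (Achmatowicz rearrangement); the carbinol carbon, now C2, is not touched and the anomeric carbon is left as an inconsequential mixture.

Step 7
Reactants: 11 (2S)-6-hydroxy-2-[13-(2-methyl-1,3-dioxolan-2-yl)tridecyl]-2H-pyran-3(6H)-one
Product: 12 (6S)-6-[13-(2-methyl-1,3-dioxolan-2-yl)tridecyl]-2H-pyran-2,5(6H)-dione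
Conditions: Dess–Martin periodinane, CH2Cl2, 0 °C to rt, no base
Reagents that add atoms: none
Why: The periodinane oxidises the hemiacetal to the lactone (lactol-to-lactone oxidation) without aqueous acid, which protects the dioxolane, and without base, which would enolise C6–H towards the aromatic 5-hydroxy-2-pyranone tautomer and erase the stereocenter.

Step 8
Reactants: 12 (6S)-6-[13-(2-methyl-1,3-dioxolan-2-yl)tridecyl]-2H-pyran-2,5(6H)-dione
Product: 13 (6S)-6-[13-(2-methyl-1,3-dioxolan-2-yl)tridecyl]oxane-2,5-dione
Conditions: H2 (1 atm), Pd/C, EtOAc, rt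
Reagents that add atoms: none
Why: The doubly activated C3=C4 bond of the enedione is hydrogenated much faster than the ketone under neutral heterogeneous conditions (catalytic hydrogenation), and C6 takes no part.

Step 9
Reactants: 13 (6S)-6-[13-(2-methyl-1,3-dioxolan-2-yl)tridecyl]oxane-2,5-dione
Product: 15 (6S)-4-diazo-6-[13-(2-methyl-1,3-dioxolan-2-yl)tridecyl]oxane-2,5-dione, via trifluoroacetyl ketone 14 (not isolated)
Conditions: LiN(SiMe3)2, THF, −78 °C; CF3CO2CH2CF3, −78 °C; cold aq NH4Cl; then MsN3, Et3N, H2O (1 equiv), MeCN, rt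
Reagents that add atoms: methanesulfonyl azide, CS(=O)(=O)N=[N+]=[N-]
Why: Kinetic deprotonation should take the ketone α-methylene C4 in preference to the hindered, oxygen-substituted C6 methine and the less acidic lactone α-methylene C3, C-trifluoroacetylation turns C4 into a 1,3-dicarbonyl carbon, and the sulfonyl azide then transfers N2 with loss of the trifluoroacetyl group as the N-sulfonyl amide (detrifluoroacetylative Regitz diazo transfer).

Step 10
Reactants: 15 (6S)-4-diazo-6-[13-(2-methyl-1,3-dioxolan-2-yl)tridecyl]oxane-2,5-dione; 10 water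
Product: 18 (2S,3S)-2-[13-(2-methyl-1,3-dioxolan-2-yl)tridecyl]-5-oxooxolane-3-carboxylic acid, via ketene 16 (not isolated), via acid enol 17 (not isolated)
Conditions: hν (medium-pressure Hg lamp, Pyrex, λ > 300 nm), degassed THF/H2O (9:1), 10 °C
Reagents that add atoms: none
Why: Light expels N2 from the ring-locked s-Z α-diazo ketone and, in step with it or through the singlet acyl carbene, the C6–C5 bond moves over to C4, so that C5 leaves the ring and becomes the ketene carbon of 16 (photochemical Wolff rearrangement in its ring-contracting form, known for cyclic 2-diazo ketones including cases where an oxygen-bearing ring carbon migrates). The five-membered lactone thus arises by a 1,2-shift with excision of one ring atom, so exo and endo labels do not apply, and its new bond is C6–C4 of the oxane, which is C2–C3 of the oxolane. C6 migrates with retention and appears unchanged as the 2S center. Water 10 adds to the ketene to give acid enol 17, and the proton should then reach C3 from the face not covered by the neighbouring C2 chain, which leaves carboxyl and chain cis (3S) under kinetic control. The step needs the shift to outrun the 1,2-hydrogen shift from the C3 methylene and O–H insertion of the carbene; the enforced s-Z geometry favours the concerted shift, and any hydrogen shift would only return enedione 12, which re-enters at step 8.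

Step 11
Reactants: 18 (2S,3S)-2-[13-(2-methyl-1,3-dioxolan-2-yl)tridecyl]-5-oxooxolane-3-carboxylic acid
Product: 19 (2S,3S)-2-[13-(2-methyl-1,3-dioxolan-2-yl)tridecyl]-5-oxooxolane-3,4-dicarboxylic acid (C4 epimers)
Conditions: MeOMgOCO2Me (2 M in DMF, excess), 130 °C; ice-cold 1 M HCl to pH 2, immediate extraction
Reagents that add atoms: methyl magnesium carbonate, COC(=O)O[Mg]OC
Why: The methoxide-level base enolises only the lactone α-carbon C4 and the carboxylation is pulled forward by the magnesium chelate of the α-carboxy lactone (Stiles carboxylation), while C3 is α only to a magnesium carboxylate and should keep its configuration.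

Step 12
Reactants: 19 (2S,3S)-2-[13-(2-methyl-1,3-dioxolan-2-yl)tridecyl]-5-oxooxolane-3,4-dicarboxylic acid
Product: 21 (2S,3S)-4-methylidene-2-[13-(2-methyl-1,3-dioxolan-2-yl)tridecyl]-5-oxooxolane-3-carboxylic acid, via Mannich base 20 (not isolated)
Conditions: 37% aq HCHO, PhNHMe, NaOAc, AcOH, rt
Reagents that add atoms: formaldehyde, C=O
Why: The malonic half-acid condenses at C4 with the iminium ion from formaldehyde and N-methylaniline, and loss of CO2 with expulsion of the aniline leaves the exocyclic methylene (decarboxylative Mannich methylenation) in a buffered medium too mild to epimerise C3 or to move the double bond into the ring.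

Step 13
Reactants: 21 (2S,3S)-4-methylidene-2-[13-(2-methyl-1,3-dioxolan-2-yl)tridecyl]-5-oxooxolane-3-carboxylic acid; 10 water
Product: 22 allo-pertusaric acid, (2S,3S)-4-methylidene-5-oxo-2-(14-oxopentadecyl)oxolane-3-carboxylic acid
Conditions: 1 M HCl, THF, rt
Reagents that add atoms: none
Why: Acid-catalysed hydrolysis of the dioxolane through its oxocarbenium ion frees the methyl ketone (acetal hydrolysis), and the α-methylene lactone, the acid and both stereocenters are stable to dilute aqueous acid at room temperature.

Compound list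
1 | ω-pentadecalactone (oxacyclohexadecan-2-one) | O=C1CCCCCCCCCCCCCCO1 | starting material
2 | 15-hydroxy-N-methoxy-N-methylpentadecanamide (Weinreb amide) | CON(C)C(=O)CCCCCCCCCCCCCCO | intermediate
3 | 16-hydroxyhexadecan-2-one | CC(=O)CCCCCCCCCCCCCCO | intermediate
4 | 15-oxohexadecanoic acid | CC(=O)CCCCCCCCCCCCCC(=O)O | intermediate
5 | furan | c1ccoc1 | starting material
6 | 15-oxohexadecanoic trifluoroacetic anhydride (mixed anhydride) | CC(=O)CCCCCCCCCCCCCC(=O)OC(=O)C(F)(F)F | intermediate
7 | 1-(furan-2-yl)hexadecane-1,15-dione | CC(=O)CCCCCCCCCCCCCC(=O)c1ccco1 | intermediate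
8 | 1-(furan-2-yl)-14-(2-methyl-1,3-dioxolan-2-yl)tetradecan-1-one | O=C(c1ccco1)CCCCCCCCCCCCCC2(C)OCCO2 | intermediate
9 | (1S)-1-(furan-2-yl)-14-(2-methyl-1,3-dioxolan-2-yl)tetradecan-1-ol | O[C@H](c1ccco1)CCCCCCCCCCCCCC2(C)OCCO2 | intermediate
10 | water | O | starting material
11 | (2S)-6-hydroxy-2-[13-(2-methyl-1,3-dioxolan-2-yl)tridecyl]-2H-pyran-3(6H)-one | OC1C=CC(=O)[C@H](CCCCCCCCCCCCCC2(C)OCCO2)O1 | intermediate
12 | (6S)-6-[13-(2-methyl-1,3-dioxolan-2-yl)tridecyl]-2H-pyran-2,5(6H)-dione | O=C1C=CC(=O)[C@H](CCCCCCCCCCCCCC2(C)OCCO2)O1 | intermediate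
13 | (6S)-6-[13-(2-methyl-1,3-dioxolan-2-yl)tridecyl]oxane-2,5-dione | O=C1CCC(=O)[C@H](CCCCCCCCCCCCCC2(C)OCCO2)O1 | intermediate
14 | (6S)-6-[13-(2-methyl-1,3-dioxolan-2-yl)tridecyl]-4-(trifluoroacetyl)oxane-2,5-dione (trifluoroacetyl ketone, enolised) | O=C1CC(C(=O)C(F)(F)F)C(=O)[C@H](CCCCCCCCCCCCCC2(C)OCCO2)O1 | intermediate
15 | (6S)-4-diazo-6-[13-(2-methyl-1,3-dioxolan-2-yl)tridecyl]oxane-2,5-dione | O=C1CC(=[N+]=[N-])C(=O)[C@H](CCCCCCCCCCCCCC2(C)OCCO2)O1 | intermediate
16 | (5S)-5-[13-(2-methyl-1,3-dioxolan-2-yl)tridecyl]-4-(oxomethylidene)oxolan-2-one (ketene) | O=C=C1CC(=O)O[C@H]1CCCCCCCCCCCCCC2(C)OCCO2 | intermediate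
17 | (5S)-4-(dihydroxymethylidene)-5-[13-(2-methyl-1,3-dioxolan-2-yl)tridecyl]oxolan-2-one (acid enol) | OC(O)=C1CC(=O)O[C@H]1CCCCCCCCCCCCCC2(C)OCCO2 | intermediate
18 | (2S,3S)-2-[13-(2-methyl-1,3-dioxolan-2-yl)tridecyl]-5-oxooxolane-3-carboxylic acid (cis) | C1C(=O)O[C@@H](CCCCCCCCCCCCCC2(C)OCCO2)[C@H]1C(=O)O | intermediate
19 | (2S,3S)-2-[13-(2-methyl-1,3-dioxolan-2-yl)tridecyl]-5-oxooxolane-3,4-dicarboxylic acid (C4 epimers) | OC(=O)C1C(=O)O[C@@H](CCCCCCCCCCCCCC2(C)OCCO2)[C@H]1C(=O)O | intermediate
20 | (2S,3S)-4-{[methyl(phenyl)amino]methyl}-2-[13-(2-methyl-1,3-dioxolan-2-yl)tridecyl]-5-oxooxolane-3,4-dicarboxylic acid (Mannich base) | OC(=O)C1(CN(C)c3ccccc3)C(=O)O[C@@H](CCCCCCCCCCCCCC2(C)OCCO2)[C@H]1C(=O)O | intermediate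
21 | (2S,3S)-4-methylidene-2-[13-(2-methyl-1,3-dioxolan-2-yl)tridecyl]-5-oxooxolane-3-carboxylic acid | C=C1C(=O)O[C@@H](CCCCCCCCCCCCCC2(C)OCCO2)[C@H]1C(=O)O | intermediate
22 | allo-pertusaric acid, (2S,3S)-4-methylidene-5-oxo-2-(14-oxopentadecyl)oxolane-3-carboxylic acid | C=C1C(=O)O[C@@H](CCCCCCCCCCCCCC(C)=O)[C@H]1C(=O)O | target

Total step count: 13. Longest linear sequence: 13 steps, from 1 to 22; furan 5 and water 10 enter as commercial materials.

Steps most likely to fail

Step 10. The protonation of acid enol 17 may show poor facial selectivity, so that the more stable trans acid dominates. The fallback sets out from 15 and sets C3 by catalyst approach instead of by protonation. The photolysis mixture, then rich in the C3 epimer (2S,3R)-2-[13-(2-methyl-1,3-dioxolan-2-yl)tridecyl]-5-oxooxolane-3-carboxylic acid F1, is taken without separation into its dianion (LiN(iPr)2, THF, −78 °C) and selenenylated at C4 with PhSeBr. This gives (2S)-2-[13-(2-methyl-1,3-dioxolan-2-yl)tridecyl]-5-oxo-4-(phenylselanyl)oxolane-3-carboxylic acid F2. Oxidation with H2O2 and selenoxide syn-elimination should lead to the butenolide (2S)-2-[13-(2-methyl-1,3-dioxolan-2-yl)tridecyl]-5-oxo-2,5-dihydrofuran-3-carboxylic acid F3. Hydrogenation (H2, Rh/Al2O3, EtOAc) from the ring face opposite the C2 chain places both new hydrogens anti to the chain and returns the cis acid 18, where the route is rejoined.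

Step 9. Proton removal may occur at the wrong site under the strongly basic kinetic conditions, either at the C6 methine with loss of configuration or at the lactone α-methylene, followed by misplaced acylation. The fallback sets out from 13 and replaces the enolate by a weakly basic condensation that can only settle on a methylene next to the ketone. Bredereck's reagent, tBuOCH(NMe2)2, in toluene at 40 °C should give the enaminone (6S)-4-[(dimethylamino)methylidene]-6-[13-(2-methyl-1,3-dioxolan-2-yl)tridecyl]oxane-2,5-dione F4. 4-Acetamidobenzenesulfonyl azide in MeCN then converts it by cycloaddition and fragmentation into diazo ketone 15, where the route is rejoined.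

Step 11. C3 may epimerise towards the trans acid, or the lactone may open irreversibly, during the hot basic carboxylation. The fallback sets out from 18 and works at low temperature. The dianion (NaN(SiMe3)2, 2.2 equiv, THF, −78 °C) is aminomethylated at C4 with Eschenmoser's salt to (2S,3S)-4-[(dimethylamino)methyl]-2-[13-(2-methyl-1,3-dioxolan-2-yl)tridecyl]-5-oxooxolane-3-carboxylic acid F5. Oxidation with mCPBA gives the corresponding amine N-oxide F6, which should undergo Cope elimination on gentle warming to give 21, where the route is rejoined; steps 11 and 12 are bypassed.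

Further compounds
F1 | step 10 | (2S,3R)-2-[13-(2-methyl-1,3-dioxolan-2-yl)tridecyl]-5-oxooxolane-3-carboxylic acid (trans) | C1C(=O)O[C@@H](CCCCCCCCCCCCCC2(C)OCCO2)[C@@H]1C(=O)O
F2 | step 10 | (2S)-2-[13-(2-methyl-1,3-dioxolan-2-yl)tridecyl]-5-oxo-4-(phenylselanyl)oxolane-3-carboxylic acid (C3/C4 epimers) | c3ccccc3[Se]C1C(=O)O[C@@H](CCCCCCCCCCCCCC2(C)OCCO2)C1C(=O)O
F3 | step 10 | (2S)-2-[13-(2-methyl-1,3-dioxolan-2-yl)tridecyl]-5-oxo-2,5-dihydrofuran-3-carboxylic acid | O=C1C=C(C(=O)O)[C@H](CCCCCCCCCCCCCC2(C)OCCO2)O1
F4 | step 9 | (6S)-4-[(dimethylamino)methylidene]-6-[13-(2-methyl-1,3-dioxolan-2-yl)tridecyl]oxane-2,5-dione | CN(C)C=C1CC(=O)O[C@@H](CCCCCCCCCCCCCC2(C)OCCO2)C1=O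
F5 | step 11 | (2S,3S)-4-[(dimethylamino)methyl]-2-[13-(2-methyl-1,3-dioxolan-2-yl)tridecyl]-5-oxooxolane-3-carboxylic acid | CN(C)CC1C(=O)O[C@@H](CCCCCCCCCCCCCC2(C)OCCO2)[C@H]1C(=O)O
F6 | step 11 | (2S,3S)-4-[(dimethylamino)methyl]-2-[13-(2-methyl-1,3-dioxolan-2-yl)tridecyl]-5-oxooxolane-3-carboxylic acid N-oxide | C[N+](C)([O-])CC1C(=O)O[C@@H](CCCCCCCCCCCCCC2(C)OCCO2)[C@H]1C(=O)O
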